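**Retrosynthetic overview**

- The route ends with O‑sulfation of the one free phenol of an otherwise fully benzylated terphenyl, then hydrogenolysis of eight benzyl ethers. No ring is built: rings A (sulfated), B (central) and C (terminal) are all bought as phloroglucinol derivatives.
- Key disconnection: the bond from C2 of ring A to the ring B carbon that lies between two oxygen‑bearing carbons. It is made by dirhodium‑carbene C–H arylation of hexa‑O‑benzyl difucol (rings B–C) with the ortho‑quinone diazide of ring A, with loss of N2.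
- Enabling feature: in ring A the sulfated oxygen sits on C1, next to the inter‑ring carbon C2, so the O–C1–C2 unit is the C=O/C=N2 unit of an ortho‑quinone diazide and its carbonyl oxygen returns as the only free hydroxyl. In ring B the bond‑forming carbon is a C–H flanked by two C–O carbons and para to a third, and the protected B–C biaryl has four such C–H sites, all equivalent by symmetry.
- Rings B–C: iodination of 1,3,5‑tris(benzyloxy)benzene, then Ullmann homocoupling (B–C bond first, A–B bond second).
- Ring A: 2‑nitrophloroglucinol, bis‑benzylation, nitro reduction, diazotization.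

Key step: step 6

Assumption: the target SMILES carries no stereodescriptor, so the hindered A–B axis is taken as unassigned and is formed as the racemate; sulfate monoesters are drawn as free acids as in the target, are meant to be handled as sodium salts, and the free acid is released only at the end by cold cation exchange.

**Route**

Step 1
Reactants: 1 1,3,5-tris(benzyloxy)benzene
Product: 2 1,3,5-tris(benzyloxy)-2-iodobenzene
Conditions: NIS (1.0 equiv), CH2Cl2, 0 °C, dark
Reagents that add atoms: N-iodosuccinimide, O=C1CCC(=O)N1I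
Why: Electrophilic aromatic iodination of a triply activated arene whose three ring C–H positions are equivalent, so one equivalent of NIS should give the mono-iodide.

Step 2
Reactants: 2 1,3,5-tris(benzyloxy)-2-iodobenzene (2 equiv)
Product: 3 2,2',4,4',6,6'-hexakis(benzyloxy)-1,1'-biphenyl
Conditions: activated Cu bronze (excess), DMF, 150 °C, argon
Reagents that add atoms: none
Why: Ullmann reductive homocoupling, the classical entry to 2,2',6,6'-tetraalkoxybiphenyls from 2-iodo-1,3-dialkoxybenzenes, should join the two identical halves.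

Step 3
Reactants: 4 2-nitrobenzene-1,3,5-triol (2-nitrophloroglucinol)
Product: 5 3,5-bis(benzyloxy)-2-nitrophenol
Conditions: BnBr (2.1 equiv), K2CO3 (2.2 equiv), DMF, 0 °C to rt
Reagents that add atoms: benzyl bromide, BrCc1ccccc1
Why: In this Williamson ether synthesis the hydroxyl para to the nitro group reacts first and one ortho hydroxyl second, while the last one is held in a hydrogen bond to the nitro group and should stay free, as in the 4,6-di-O-benzylation of 2-acylphloroglucinols.

Step 4
Reactants: 5 3,5-bis(benzyloxy)-2-nitrophenol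
Product: 6 2-amino-3,5-bis(benzyloxy)phenol
Conditions: Na2S2O4, THF/EtOH/H2O, 50 °C, argon; used at once
Reagents that add atoms: none
Why: Dithionite reduction of an aromatic nitro group leaves benzyl ethers untouched and should give the air-sensitive ortho-aminophenol.

Step 5
Reactants: 6 2-amino-3,5-bis(benzyloxy)phenol
Product: 8 3,5-bis(benzyloxy)-6-diazocyclohexa-2,4-dien-1-one, via diazonium chloride 7 (not isolated)
Conditions: NaNO2, aq. HCl, THF, 0 °C; then NaHCO3 to pH 7, dark
Reagents that add atoms: sodium nitrite, [Na+].[O-]N=O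
Why: Classical diazotization of an ortho-aminophenol; the diazonium ion next to the hydroxyl should lose its proton on neutralisation to give the neutral ortho-quinone diazide.

Step 6
Reactants: 3 2,2',4,4',6,6'-hexakis(benzyloxy)-1,1'-biphenyl (2.5 equiv, excess recovered); 8 3,5-bis(benzyloxy)-6-diazocyclohexa-2,4-dien-1-one
Product: 9 3,5-bis(benzyloxy)-2-[2,4,6-tris(benzyloxy)-3-(2,4,6-tris(benzyloxy)phenyl)phenyl]phenol
Conditions: Rh2(OAc)4 (2 mol%), 1,2-dichloroethane, 70 °C, 8 added slowly by syringe pump, argon
Reagents that add atoms: none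
Why: Rh2(OAc)4 should take N2 from 8 and give an electrophilic rhodium-bound 2-oxo carbene at the former diazo carbon, in effect a 2-oxidoaryl cation; a C–H carbon of 3 attacks it in a Friedel–Crafts sense, the metal leaves as ring A aromatises to the phenolate, and the arenium proton of ring B passes to that oxygen. The closest known reaction type is the dirhodium-catalysed formal aromatic C–H insertion of electron-rich arenes into carbenes from quinone diazides and cyclic 2-diazo-1,3-diketones, which delivers 2-hydroxybiaryls. No ring is closed and no stereocentre is set; the crowded A–B axis forms as the racemate. Site selectivity on the nucleophile needs no control, because the four aromatic C–H positions of 3 are equivalent by symmetry and each is ortho, ortho and para to benzyloxy groups, while the site on ring A is fixed by the diazo carbon and its neighbouring carbonyl oxygen becomes the single free hydroxyl of 9, the oxygen that has to carry the sulfate. A second arylation and O–H insertion into 9 should be held back by the excess of 3 and the slow addition of 8, and intramolecular attack on the unactivated phenyl ring of a benzyl ether is expected to lose against the far more nucleophilic triply oxygenated ring.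

Step 7
Reactants: 9 3,5-bis(benzyloxy)-2-[2,4,6-tris(benzyloxy)-3-(2,4,6-tris(benzyloxy)phenyl)phenyl]phenol
Product: 10 3,5-bis(benzyloxy)-2-[2,4,6-tris(benzyloxy)-3-(2,4,6-tris(benzyloxy)phenyl)phenyl]phenyl hydrogen sulfate
Conditions: SO3·NMe3 (5 equiv), Et3N, DMF, 60 °C; aq. NaHCO3 work-up
Reagents that add atoms: sulfur trioxide–trimethylamine complex, C[N+](C)(C)S(=O)(=O)[O-]
Why: O-Sulfation of a phenol with a sulfur trioxide–amine complex; 9 holds a single free hydroxyl, so no question of selectivity arises.

Step 8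
Reactants: 10 3,5-bis(benzyloxy)-2-[2,4,6-tris(benzyloxy)-3-(2,4,6-tris(benzyloxy)phenyl)phenyl]phenyl hydrogen sulfate
Product: 11 2-[2,4,6-trihydroxy-3-(2,4,6-trihydroxyphenyl)phenyl]-3,5-dihydroxyphenyl hydrogen sulfate (target)
Conditions: H2 (1 atm), Pd(OH)2/C, THF/MeOH/H2O, rt, argon handling; then Dowex 50W (H+ form), H2O/MeOH, 0 °C, freeze-drying
Reagents that add atoms: none
Why: Hydrogenolysis of benzyl aryl ethers over palladium should free all eight phenols, since aryl sulfate monoester salts survive neutral hydrogenolysis, and brief cold cation exchange gives the free acid.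

**Compound list**

1 | 1,3,5-tris(benzyloxy)benzene | c1c(OCc2ccccc2)cc(OCc2ccccc2)cc1OCc1ccccc1 | starting material
2 | 1,3,5-tris(benzyloxy)-2-iodobenzene | Ic1c(OCc2ccccc2)cc(OCc2ccccc2)cc1OCc1ccccc1 | intermediate
3 | 2,2',4,4',6,6'-hexakis(benzyloxy)-1,1'-biphenyl | c1c(OCc2ccccc2)cc(OCc2ccccc2)c(-c2c(OCc3ccccc3)cc(OCc3ccccc3)cc2OCc2ccccc2)c1OCc1ccccc1 | intermediate
4 | 2-nitrobenzene-1,3,5-triol (2-nitrophloroglucinol) | O=[N+]([O-])c1c(O)cc(O)cc1O | starting material
5 | 3,5-bis(benzyloxy)-2-nitrophenol | O=[N+]([O-])c1c(O)cc(OCc2ccccc2)cc1OCc1ccccc1 | intermediate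
6 | 2-amino-3,5-bis(benzyloxy)phenol | Nc1c(O)cc(OCc2ccccc2)cc1OCc1ccccc1 | intermediate
7 | 2,4-bis(benzyloxy)-6-hydroxybenzenediazonium chloride | N#[N+]c1c(O)cc(OCc2ccccc2)cc1OCc1ccccc1.[Cl-] | intermediate (not isolated)
8 | 3,5-bis(benzyloxy)-6-diazocyclohexa-2,4-dien-1-one | O=C1C=C(OCc2ccccc2)C=C(OCc2ccccc2)C1=[N+]=[N-] | intermediate
9 | 3,5-bis(benzyloxy)-2-[2,4,6-tris(benzyloxy)-3-(2,4,6-tris(benzyloxy)phenyl)phenyl]phenol | Oc1cc(OCc2ccccc2)cc(OCc2ccccc2)c1-c1c(OCc2ccccc2)cc(OCc2ccccc2)c(-c2c(OCc3ccccc3)cc(OCc3ccccc3)cc2OCc2ccccc2)c1OCc1ccccc1 | intermediate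
10 | 3,5-bis(benzyloxy)-2-[2,4,6-tris(benzyloxy)-3-(2,4,6-tris(benzyloxy)phenyl)phenyl]phenyl hydrogen sulfate | O=S(=O)(O)Oc1cc(OCc2ccccc2)cc(OCc2ccccc2)c1-c1c(OCc2ccccc2)cc(OCc2ccccc2)c(-c2c(OCc3ccccc3)cc(OCc3ccccc3)cc2OCc2ccccc2)c1OCc1ccccc1 | intermediate
11 | 2-[2,4,6-trihydroxy-3-(2,4,6-trihydroxyphenyl)phenyl]-3,5-dihydroxyphenyl hydrogen sulfate | O=S(=O)(O)Oc1cc(O)cc(O)c1-c1c(O)cc(O)c(-c2c(O)cc(O)cc2O)c1O | target

**Step count and risks**

Total step count: 8. Longest linear sequence: 6 steps (steps 3, 4, 5, 6, 7, 8, from compound 4).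

Steps most likely to fail:

1. Step 6. The rhodium carbene may be used up faster by attack on the phenyl ring of the neighbouring benzyl ether, by insertion into the O–H bond of the product or by a second arylation than by the crowded C–H carbon of the biaryl, or the electron-rich diazide may resist loss of N2. Fallback: a Suzuki–Miyaura coupling with both partners functionalised, setting out from 8 and 3 and coming back at 9. From 8, KI in aq. HCl/MeCN at 0 °C to rt (iododediazoniation) would give 3,5-bis(benzyloxy)-2-iodophenol F1. From 3 (in excess), NIS in CH2Cl2 would give 2,2',4,4',6,6'-hexakis(benzyloxy)-3-iodo-1,1'-biphenyl F2, and Miyaura borylation (B2pin2, KOAc, Pd(OAc)2/SPhos, dioxane, 90 °C) would turn it into 2-[2,4,6-tris(benzyloxy)-3-(2,4,6-tris(benzyloxy)phenyl)phenyl]-4,4,5,5-tetramethyl-1,3,2-dioxaborolane F3. Coupling of F1 with F3 (Pd(OAc)2/SPhos, K3PO4, toluene/H2O, 90 °C) would then give 9.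

2. Step 2. Reductive loss of iodine or thermal benzyl migration may outrun the coupling at the doubly flanked carbon. Fallback: an unsymmetrical Suzuki–Miyaura assembly of the same biaryl, setting out from 2 and coming back at 3. Miyaura borylation of one portion of 2 (B2pin2, KOAc, Pd(OAc)2/SPhos, dioxane, 90 °C) would give 2-[2,4,6-tris(benzyloxy)phenyl]-4,4,5,5-tetramethyl-1,3,2-dioxaborolane F4, and coupling of F4 with a second portion of 2 (Pd(OAc)2/SPhos, K3PO4, toluene/H2O, 90 °C) would give 3.

3. Step 8. Acid-promoted loss of the sulfate during exhaustive hydrogenolysis and ion exchange, or stalling of the debenzylation of a charged, poorly soluble salt. Fallback: a masked, neutral sulfate carried through the deprotection, setting out from 9 and coming back at 11 (it takes the place of steps 7 and 8). 2,2,2-Trichloroethyl chlorosulfate (ClC(Cl)(Cl)COS(=O)(=O)Cl), Et3N and DMAP in THF would give the chromatographable mixed diester 3,5-bis(benzyloxy)-2-[2,4,6-tris(benzyloxy)-3-(2,4,6-tris(benzyloxy)phenyl)phenyl]phenyl 2,2,2-trichloroethyl sulfate F5. Pd/C with ammonium formate in MeOH/THF would then remove the trichloroethyl group and all eight benzyl ethers in one operation to give 11 after cold cation exchange.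

Further compounds
F1 | step 6 | 3,5-bis(benzyloxy)-2-iodophenol | Oc1cc(OCc2ccccc2)cc(OCc2ccccc2)c1I
F2 | step 6 | 2,2',4,4',6,6'-hexakis(benzyloxy)-3-iodo-1,1'-biphenyl | Ic1c(OCc2ccccc2)cc(OCc2ccccc2)c(-c2c(OCc3ccccc3)cc(OCc3ccccc3)cc2OCc2ccccc2)c1OCc1ccccc1
F3 | step 6 | 2-[2,4,6-tris(benzyloxy)-3-(2,4,6-tris(benzyloxy)phenyl)phenyl]-4,4,5,5-tetramethyl-1,3,2-dioxaborolane | CC1(C)OB(OC1(C)C)c1c(OCc2ccccc2)cc(OCc2ccccc2)c(-c2c(OCc3ccccc3)cc(OCc3ccccc3)cc2OCc2ccccc2)c1OCc1ccccc1
F4 | step 2 | 2-[2,4,6-tris(benzyloxy)phenyl]-4,4,5,5-tetramethyl-1,3,2-dioxaborolane | CC1(C)OB(OC1(C)C)c1c(OCc2ccccc2)cc(OCc2ccccc2)cc1OCc1ccccc1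
F5 | step 8 | 3,5-bis(benzyloxy)-2-[2,4,6-tris(benzyloxy)-3-(2,4,6-tris(benzyloxy)phenyl)phenyl]phenyl 2,2,2-trichloroethyl sulfate | ClC(Cl)(Cl)COS(=O)(=O)Oc1cc(OCc2ccccc2)cc(OCc2ccccc2)c1-c1c(OCc2ccccc2)cc(OCc2ccccc2)c(-c2c(OCc3ccccc3)cc(OCc3ccccc3)cc2OCc2ccccc2)c1OCc1ccccc1
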